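The lower flavan-3,4-diol is cut at C4–C4a. C4a of its ring A lies para to the C7 oxygen and ortho to O1, so it is the nucleophilic carbon of a resorcinol ether, and the C3/C4 cis-diol anti to the C2 aryl group is the footprint of OsO4 on a flav-3-ene. The key step is therefore a gold-catalysed 6-endo hydroarylation that closes ring C from an enantioenriched aryl propargyl ether whose alkyne carbons become C3 and C4. The precursor already carries the benzylated robinetinidol unit, joined by a flavan-4-yl cation alkylation to a bromopyrogallol that becomes the lower ring B.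

Key step: step 8

Remark: (+)-dihydrorobinetin, 5-bromopyrogallol and 3-(benzyloxy)phenol are taken as catalogue compounds, and the Ph-pybox enantiomer for the propargylic etherification is fixed by a trial run, because the chiral upper unit may add its own bias.

Abbreviations: Bn = benzyl; U = (2R,3S,4S)-3,7-bis(benzyloxy)-2-[3,4,5-tris(benzyloxy)phenyl]chroman-4-yl, the protected upper unit bonded through its C4.

Step 1
Reactants: 1 (+)-dihydrorobinetin [(2R,3R)-3,7-dihydroxy-2-(3,4,5-trihydroxyphenyl)chroman-4-one]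
Product: 2 (2R,3R)-7-(benzyloxy)-3-hydroxy-2-[3,4,5-tris(benzyloxy)phenyl]chroman-4-one
Conditions: BnBr (4.4 equiv), K2CO3 (6 equiv), DMF, rt, Ar
Reagents that add atoms: benzyl bromide, BrCc1ccccc1
Why: Williamson etherification with carbonate should benzylate only the four phenols and leave the secondary C3 alcohol free, and the mild base at room temperature under argon should spare the C2 and C3 centers from ring opening and the ketol from oxidation.

Step 2
Reactants: 2 tetra-O-benzyl dihydrorobinetin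
Product: 3 (2R,3S,4R)-7-(benzyloxy)-2-[3,4,5-tris(benzyloxy)phenyl]chroman-3,4-diol
Conditions: NaBH4 (excess), THF/MeOH, 0 °C → rt; aq. NH4Cl
Reagents that add atoms: none
Why: Carbonyl reduction of a 2,3-trans-dihydroflavonol by borohydride should give mainly the 3,4-trans diol, and the C4 configuration is in any case lost in step 3.

Step 3
Reactants: 3 tetra-O-benzyl flavan-3,4-diol; 4 5-bromopyrogallol (5-bromobenzene-1,2,3-triol, 5 equiv)
Product: 6 (2R,3S,4S)-7-(benzyloxy)-4-(6-bromo-2,3,4-trihydroxyphenyl)-2-[3,4,5-tris(benzyloxy)phenyl]chroman-3-ol, via flavan-4-yl cation 5 (not isolated)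
Conditions: BF3·OEt2 (1.5 equiv), THF/CH2Cl2, 0 °C → rt, Ar; aq. NaHCO3
Reagents that add atoms: none
Why: This is the acid-promoted flavan-3,4-diol/phenol condensation, in which the 4-OH ionises to cation 5 (stabilised by the para C7 oxygen and O1) and is captured in a Friedel–Crafts alkylation by the carbon of the free triphenol 4 that is ortho and para to hydroxyl groups, a far better nucleophile than the benzyl ether rings of 3, so self-condensation should stay low; the arene adds anti to the 3-OH of the half-chair with the 2-aryl group equatorial, which should set C4 as S (3,4-trans).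

Step 4
Reactants: 6 bromo tetraol
Product: 7 5-bromo-1,2,3-tris(benzyloxy)-4-U-benzene (octa-O-benzyl aryl bromide)
Conditions: NaH (6 equiv), BnBr (6 equiv), n-Bu4NI (cat.), DMF, 0 °C → rt, Ar
Reagents that add atoms: benzyl bromide, BrCc1ccccc1
Why: Williamson etherification under irreversible deprotonation benzylates the three remaining phenols and the C3 alcohol, and no stereocenter is touched.

Step 5
Reactants: 7 octa-O-benzyl aryl bromide
Product: 10 3,4,5-tris(benzyloxy)-2-U-benzaldehyde, via aryllithium 8 (not isolated), via lithium hemiaminal alkoxide 9 (not isolated)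
Conditions: n-BuLi (1.1 equiv), THF, −78 °C; DMF, −78 → 0 °C; aq. NH4Cl
Reagents that add atoms: N,N-dimethylformamide, CN(C)C=O
Why: Bromine–lithium exchange is faster than any deprotonation at −78 °C, and the aryllithium is formylated by DMF (Bouveault-type formylation) through adduct 9, which collapses on work-up.

Step 6
Reactants: 10 aldehyde
Product: 12 1-[3,4,5-tris(benzyloxy)-2-U-phenyl]prop-2-yn-1-yl acetate (both carbinol epimers), via bromomagnesium propargylic alkoxide 11 (not isolated)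
Conditions: HC≡CMgBr (1.5 equiv), THF, 0 °C; then Ac2O (4 equiv), DMAP (cat.), 0 °C → rt
Reagents that add atoms: ethynylmagnesium bromide, C#C[Mg]Br; acetic anhydride, CC(=O)OC(C)=O
Why: Grignard 1,2-addition to the hindered aldehyde is followed by acetylation of the magnesium alkoxide in the same flask; the new carbinol center forms without control, which is harmless because step 7 is stereoconvergent.

Step 7
Reactants: 12 propargylic acetate; 13 3-(benzyloxy)phenol (2 equiv)
Product: 14 (S)-1-[3,4,5-tris(benzyloxy)-2-U-phenyl]prop-2-yn-1-yl 3-(benzyloxy)phenyl ether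
Conditions: (CuOTf)2·C6H6 (5 mol%), 2,6-bis(4-phenyl-4,5-dihydrooxazol-2-yl)pyridine (Ph-pybox, 12 mol%, the enantiomer that gives the S ether), i-Pr2NEt, CH2Cl2, −10 °C
Reagents that add atoms: none
Why: In this copper-catalysed enantioselective propargylic etherification the monovalent copper acetylide loses acetate to give a copper allenylidene in which the old carbinol center is planar, so both epimers of 12 converge, and the phenoxide of 13 adds to the γ-carbon on the face left open by the pybox ligand, which should set the propargylic center as S under catalyst control.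

Step 8
Reactants: 14 (S)-aryl propargyl ether
Product: 15 (2S)-7-(benzyloxy)-2-[3,4,5-tris(benzyloxy)-2-U-phenyl]-2H-chromene
Conditions: (t-Bu)2(2-biphenylyl)PAu(NCMe)SbF6 (3 mol%), CH2Cl2, 0 °C → rt; filtration through basic alumina
Reagents that add atoms: none
Why: The cationic monovalent gold complex binds the terminal alkyne, and the aryl ether ring attacks the terminal alkyne carbon (the future C4) through the ring carbon para to the benzyloxy group (the future C4a) in a Friedel–Crafts manner, after which rearomatisation and protodeauration release the 2H-chromene. The closest known reaction type is the gold- or platinum-catalysed intramolecular hydroarylation of aryl propargyl ethers to 2H-chromenes. Ring C of the lower unit closes in the 6-endo-dig mode. No stereocenter is formed; the C2 center from step 7 lies outside the bonds that change and should be retained, and it is this center that directs step 9. The step needs site selectivity between the two ortho carbons of the resorcinol ether (the carbon para to oxygen is both the more activated and the less hindered, the other lies between two oxygens), 6-endo over 5-exo closure (normal for terminal aryl propargyl ethers) and no ionisation of the benzylic propargylic carbon–oxygen bond (non-ionising solvent, low temperature, low catalyst loading).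

Step 9
Reactants: 15 (2S)-2H-chromene
Product: 16 (2R,3S,4S)-7-(benzyloxy)-2-[3,4,5-tris(benzyloxy)-2-U-phenyl]chroman-3,4-diol
Conditions: K2OsO4·2H2O (5 mol%), N-methylmorpholine N-oxide (2 equiv), acetone/THF/H2O, 0 °C → rt
Reagents that add atoms: N-methylmorpholine N-oxide, C[N+]1([O-])CCOCC1; water, O
Why: In this Upjohn dihydroxylation OsO4 adds suprafacially to the C3=C4 alkene from the face opposite the bulky C2 aryl group, which should set C3 as S and C4 as S (2,3-trans-3,4-cis).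

Step 10
Reactants: 16 nona-O-benzyl diol
Product: 17 target, (2R,3S,4S)-2-{3,4,5-trihydroxy-2-[(2R,3S,4S)-3,7-dihydroxy-2-(3,4,5-trihydroxyphenyl)chroman-4-yl]phenyl}chroman-3,4,7-triol
Conditions: H2 (1 atm), Pd(OH)2/C, THF/MeOH, NaHCO3 (trace), rt; Sephadex LH-20, Ar
Reagents that add atoms: none
Why: Hydrogenolysis of the nine benzyl ethers over Pd(OH)2/C under neutral buffered conditions should leave the benzylic C4 alcohol and the cyclic benzylic ethers of both flavan units intact, and no stereocenter is touched.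

Compound list
1 | (+)-dihydrorobinetin, (2R,3R)-3,7-dihydroxy-2-(3,4,5-trihydroxyphenyl)chroman-4-one | Oc1ccc2c(c1)O[C@H](c1cc(O)c(O)c(O)c1)[C@@H](O)C2=O | starting material
2 | (2R,3R)-7-(benzyloxy)-3-hydroxy-2-[3,4,5-tris(benzyloxy)phenyl]chroman-4-one | c1ccccc1COc1ccc2c(c1)O[C@H](c1cc(OCc3ccccc3)c(OCc3ccccc3)c(OCc3ccccc3)c1)[C@@H](O)C2=O | intermediate
3 | (2R,3S,4R)-7-(benzyloxy)-2-[3,4,5-tris(benzyloxy)phenyl]chroman-3,4-diol | c1ccccc1COc1ccc2c(c1)O[C@H](c1cc(OCc3ccccc3)c(OCc3ccccc3)c(OCc3ccccc3)c1)[C@@H](O)[C@@H]2O | intermediate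
4 | 5-bromopyrogallol (5-bromobenzene-1,2,3-triol) | Oc1cc(Br)cc(O)c1O | starting material
5 | flavan-4-yl cation of 3 | c1ccccc1COc1ccc2c(c1)O[C@H](c1cc(OCc3ccccc3)c(OCc3ccccc3)c(OCc3ccccc3)c1)[C@@H](O)[CH+]2 | intermediate (not isolated)
6 | (2R,3S,4S)-7-(benzyloxy)-4-(6-bromo-2,3,4-trihydroxyphenyl)-2-[3,4,5-tris(benzyloxy)phenyl]chroman-3-ol | c1ccccc1COc1ccc2c(c1)O[C@H](c1cc(OCc3ccccc3)c(OCc3ccccc3)c(OCc3ccccc3)c1)[C@@H](O)[C@@H]2c1c(Br)cc(O)c(O)c1O | intermediate
7 | 5-bromo-1,2,3-tris(benzyloxy)-4-U-benzene | c1ccccc1COc1ccc2c(c1)O[C@H](c1cc(OCc3ccccc3)c(OCc3ccccc3)c(OCc3ccccc3)c1)[C@@H](OCc1ccccc1)[C@@H]2c1c(Br)cc(OCc2ccccc2)c(OCc2ccccc2)c1OCc1ccccc1 | intermediate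
8 | aryllithium from 7 (Li in place of Br) | c1ccccc1COc1ccc2c(c1)O[C@H](c1cc(OCc3ccccc3)c(OCc3ccccc3)c(OCc3ccccc3)c1)[C@@H](OCc1ccccc1)[C@@H]2c1c([Li])cc(OCc2ccccc2)c(OCc2ccccc2)c1OCc1ccccc1 | intermediate (not isolated)
9 | lithium hemiaminal alkoxide (DMF adduct of 8) | c1ccccc1COc1ccc2c(c1)O[C@H](c1cc(OCc3ccccc3)c(OCc3ccccc3)c(OCc3ccccc3)c1)[C@@H](OCc1ccccc1)[C@@H]2c1c(C(O[Li])N(C)C)cc(OCc2ccccc2)c(OCc2ccccc2)c1OCc1ccccc1 | intermediate (not isolated)
10 | 3,4,5-tris(benzyloxy)-2-U-benzaldehyde | c1ccccc1COc1ccc2c(c1)O[C@H](c1cc(OCc3ccccc3)c(OCc3ccccc3)c(OCc3ccccc3)c1)[C@@H](OCc1ccccc1)[C@@H]2c1c(C=O)cc(OCc2ccccc2)c(OCc2ccccc2)c1OCc1ccccc1 | intermediate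
11 | bromomagnesium propargylic alkoxide (both epimers) | c1ccccc1COc1ccc2c(c1)O[C@H](c1cc(OCc3ccccc3)c(OCc3ccccc3)c(OCc3ccccc3)c1)[C@@H](OCc1ccccc1)[C@@H]2c1c(C(O[Mg]Br)C#C)cc(OCc2ccccc2)c(OCc2ccccc2)c1OCc1ccccc1 | intermediate (not isolated)
12 | 1-[3,4,5-tris(benzyloxy)-2-U-phenyl]prop-2-yn-1-yl acetate (both carbinol epimers) | c1ccccc1COc1ccc2c(c1)O[C@H](c1cc(OCc3ccccc3)c(OCc3ccccc3)c(OCc3ccccc3)c1)[C@@H](OCc1ccccc1)[C@@H]2c1c(C(OC(C)=O)C#C)cc(OCc2ccccc2)c(OCc2ccccc2)c1OCc1ccccc1 | intermediate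
13 | 3-(benzyloxy)phenol | Oc1cccc(OCc2ccccc2)c1 | starting material
14 | (S)-1-[3,4,5-tris(benzyloxy)-2-U-phenyl]prop-2-yn-1-yl 3-(benzyloxy)phenyl ether | c1ccccc1COc1ccc2c(c1)O[C@H](c1cc(OCc3ccccc3)c(OCc3ccccc3)c(OCc3ccccc3)c1)[C@@H](OCc1ccccc1)[C@@H]2c1c([C@H](C#C)Oc2cccc(OCc3ccccc3)c2)cc(OCc2ccccc2)c(OCc2ccccc2)c1OCc1ccccc1 | intermediate
15 | (2S)-7-(benzyloxy)-2-[3,4,5-tris(benzyloxy)-2-U-phenyl]-2H-chromene | c1ccccc1COc1ccc2c(c1)O[C@H](c1cc(OCc3ccccc3)c(OCc3ccccc3)c(OCc3ccccc3)c1)[C@@H](OCc1ccccc1)[C@@H]2c1c([C@H]2Oc3cc(OCc4ccccc4)ccc3C=C2)cc(OCc2ccccc2)c(OCc2ccccc2)c1OCc1ccccc1 | intermediate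
16 | (2R,3S,4S)-7-(benzyloxy)-2-[3,4,5-tris(benzyloxy)-2-U-phenyl]chroman-3,4-diol | c1ccccc1COc1ccc2c(c1)O[C@H](c1cc(OCc3ccccc3)c(OCc3ccccc3)c(OCc3ccccc3)c1)[C@@H](OCc1ccccc1)[C@@H]2c1c([C@H]2Oc3cc(OCc4ccccc4)ccc3[C@H](O)[C@@H]2O)cc(OCc2ccccc2)c(OCc2ccccc2)c1OCc1ccccc1 | intermediate
17 | (2R,3S,4S)-2-{3,4,5-trihydroxy-2-[(2R,3S,4S)-3,7-dihydroxy-2-(3,4,5-trihydroxyphenyl)chroman-4-yl]phenyl}chroman-3,4,7-triol | Oc1ccc2c(c1)O[C@H](c1cc(O)c(O)c(O)c1)[C@@H](O)[C@@H]2c1c([C@H]2Oc3cc(O)ccc3[C@H](O)[C@@H]2O)cc(O)c(O)c1O | target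

Total step count: 10. Longest linear sequence: 10 steps (from 1).

Steps most likely to fail

Step 3. Capture of cation 5 by the bromine-deactivated, hindered carbon of 4 may be slow, so that O-alkylation, attack by the benzyl ether rings of a second molecule of 3 or attack syn to the 3-OH erodes yield and the C4 configuration. The fallback makes the C4–aryl bond by Sonogashira coupling and closes the upper ring C with the gold chemistry of step 8, so that no cation has to choose between arenes. It sets out from 4 and 13 and comes back at 7. 4 is benzylated (BnBr, K2CO3, DMF) to 5-bromo-1,2,3-tris(benzyloxy)benzene F1, which is iodinated next to bromine (N-iodosuccinimide, CF3CO2H cat., MeCN) to 1-bromo-2-iodo-3,4,5-tris(benzyloxy)benzene F2. Commercial 3,4,5-tris(benzyloxy)benzaldehyde is converted as in step 6 into racemic 1-[3,4,5-tris(benzyloxy)phenyl]prop-2-yn-1-yl acetate F3 and then, with 13 as in step 7, into (S)-1-[3,4,5-tris(benzyloxy)phenyl]prop-2-yn-1-yl 3-(benzyloxy)phenyl ether F4. Sonogashira coupling of F4 with F2 at the carbon–iodine bond (PdCl2(PPh3)2, CuI, Et3N, THF) should give the diaryl alkyne (R)-1-[3,4,5-tris(benzyloxy)phenyl]-3-[6-bromo-2,3,4-tris(benzyloxy)phenyl]prop-2-yn-1-yl 3-(benzyloxy)phenyl ether F5 (same spatial arrangement as F4; only the descriptor changes). Gold-catalysed 6-endo hydroarylation as in step 8 should give (2S)-7-(benzyloxy)-4-[6-bromo-2,3,4-tris(benzyloxy)phenyl]-2-[3,4,5-tris(benzyloxy)phenyl]-2H-chromene F6. Hydroboration–oxidation (BH3·THF; NaOH, H2O2) places boron on C3 anti to the C2 aryl group and hydrogen on C4 on the same face, which should give the 2,3-trans-3,4-trans alcohol (2R,3S,4S)-7-(benzyloxy)-4-[6-bromo-2,3,4-tris(benzyloxy)phenyl]-2-[3,4,5-tris(benzyloxy)phenyl]chroman-3-ol F7. Benzylation of its C3 hydroxyl (NaH, BnBr, DMF) gives 7.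

Step 7. The bulky chiral ortho substituent may override the ligand, so that facial selectivity at the allenylidene is poor, or the phenol may react through carbon instead of oxygen. The fallback replaces the copper allenylidene by an SN2 etherification with inversion. It sets out from 10 and comes back at 14. Ethynylmagnesium bromide is added to 10 without the acetic anhydride quench; the two carbinol epimers are diastereomers and are separated by chromatography into (R)-1-[3,4,5-tris(benzyloxy)-2-U-phenyl]prop-2-yn-1-ol F8 and its (S)-epimer F9. Mitsunobu reaction of F8 with 13 (PPh3, diisopropyl azodicarboxylate, toluene, 0 °C) inverts the carbinol center and should give 14; F9 is set aside.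

Step 8. Ring closure at the ortho carbon between the two oxygens would give the 5-benzyloxy isomer, and gold-induced ionisation of the propargylic ether would scramble C2. The fallback blocks the unwanted ortho carbon with a bromine that the final hydrogenolysis removes. It sets out from 12 and comes back at 17. Commercial 2-bromoresorcinol is monobenzylated (BnBr, K2CO3, acetone) to 3-(benzyloxy)-2-bromophenol F10, which takes the place of 13 in step 7 and should give (S)-1-[3,4,5-tris(benzyloxy)-2-U-phenyl]prop-2-yn-1-yl 3-(benzyloxy)-2-bromophenyl ether F11. Gold-catalysed closure of F11 can then occur only para to the benzyloxy group and should give (2S)-7-(benzyloxy)-8-bromo-2-[3,4,5-tris(benzyloxy)-2-U-phenyl]-2H-chromene F12. Dihydroxylation as in step 9 gives (2R,3S,4S)-7-(benzyloxy)-8-bromo-2-[3,4,5-tris(benzyloxy)-2-U-phenyl]chroman-3,4-diol F13, and hydrogenolysis over Pd(OH)2/C with Et3N removes the bromine together with the nine benzyl groups to give 17.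

Further compounds
F1 | step 3 | 5-bromo-1,2,3-tris(benzyloxy)benzene | Brc1cc(OCc2ccccc2)c(OCc2ccccc2)c(OCc2ccccc2)c1
F2 | step 3 | 1-bromo-2-iodo-3,4,5-tris(benzyloxy)benzene | Brc1cc(OCc2ccccc2)c(OCc2ccccc2)c(OCc2ccccc2)c1I
F3 | step 3 | 1-[3,4,5-tris(benzyloxy)phenyl]prop-2-yn-1-yl acetate (racemic) | C#CC(OC(C)=O)c1cc(OCc2ccccc2)c(OCc2ccccc2)c(OCc2ccccc2)c1
F4 | step 3 | (S)-1-[3,4,5-tris(benzyloxy)phenyl]prop-2-yn-1-yl 3-(benzyloxy)phenyl ether | C#C[C@H](Oc1cccc(OCc2ccccc2)c1)c1cc(OCc2ccccc2)c(OCc2ccccc2)c(OCc2ccccc2)c1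
F5 | step 3 | (R)-1-[3,4,5-tris(benzyloxy)phenyl]-3-[6-bromo-2,3,4-tris(benzyloxy)phenyl]prop-2-yn-1-yl 3-(benzyloxy)phenyl ether | Brc1cc(OCc2ccccc2)c(OCc2ccccc2)c(OCc2ccccc2)c1C#C[C@H](Oc1cccc(OCc2ccccc2)c1)c1cc(OCc2ccccc2)c(OCc2ccccc2)c(OCc2ccccc2)c1
F6 | step 3 | (2S)-7-(benzyloxy)-4-[6-bromo-2,3,4-tris(benzyloxy)phenyl]-2-[3,4,5-tris(benzyloxy)phenyl]-2H-chromene | c1ccccc1COc1ccc2c(c1)O[C@H](c1cc(OCc3ccccc3)c(OCc3ccccc3)c(OCc3ccccc3)c1)C=C2c1c(Br)cc(OCc2ccccc2)c(OCc2ccccc2)c1OCc1ccccc1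
F7 | step 3 | (2R,3S,4S)-7-(benzyloxy)-4-[6-bromo-2,3,4-tris(benzyloxy)phenyl]-2-[3,4,5-tris(benzyloxy)phenyl]chroman-3-ol | c1ccccc1COc1ccc2c(c1)O[C@H](c1cc(OCc3ccccc3)c(OCc3ccccc3)c(OCc3ccccc3)c1)[C@@H](O)[C@@H]2c1c(Br)cc(OCc2ccccc2)c(OCc2ccccc2)c1OCc1ccccc1
F8 | step 7 | (R)-1-[3,4,5-tris(benzyloxy)-2-U-phenyl]prop-2-yn-1-ol | c1ccccc1COc1ccc2c(c1)O[C@H](c1cc(OCc3ccccc3)c(OCc3ccccc3)c(OCc3ccccc3)c1)[C@@H](OCc1ccccc1)[C@@H]2c1c([C@@H](C#C)O)cc(OCc2ccccc2)c(OCc2ccccc2)c1OCc1ccccc1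
F9 | step 7 | (S)-1-[3,4,5-tris(benzyloxy)-2-U-phenyl]prop-2-yn-1-ol | c1ccccc1COc1ccc2c(c1)O[C@H](c1cc(OCc3ccccc3)c(OCc3ccccc3)c(OCc3ccccc3)c1)[C@@H](OCc1ccccc1)[C@@H]2c1c([C@H](C#C)O)cc(OCc2ccccc2)c(OCc2ccccc2)c1OCc1ccccc1
F10 | step 8 | 3-(benzyloxy)-2-bromophenol | Oc1cccc(OCc2ccccc2)c1Br
F11 | step 8 | (S)-1-[3,4,5-tris(benzyloxy)-2-U-phenyl]prop-2-yn-1-yl 3-(benzyloxy)-2-bromophenyl ether | c1ccccc1COc1ccc2c(c1)O[C@H](c1cc(OCc3ccccc3)c(OCc3ccccc3)c(OCc3ccccc3)c1)[C@@H](OCc1ccccc1)[C@@H]2c1c([C@H](C#C)Oc2cccc(OCc3ccccc3)c2Br)cc(OCc2ccccc2)c(OCc2ccccc2)c1OCc1ccccc1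
F12 | step 8 | (2S)-7-(benzyloxy)-8-bromo-2-[3,4,5-tris(benzyloxy)-2-U-phenyl]-2H-chromene | c1ccccc1COc1ccc2c(c1)O[C@H](c1cc(OCc3ccccc3)c(OCc3ccccc3)c(OCc3ccccc3)c1)[C@@H](OCc1ccccc1)[C@@H]2c1c([C@H]2Oc3c(Br)c(OCc4ccccc4)ccc3C=C2)cc(OCc2ccccc2)c(OCc2ccccc2)c1OCc1ccccc1
F13 | step 8 | (2R,3S,4S)-7-(benzyloxy)-8-bromo-2-[3,4,5-tris(benzyloxy)-2-U-phenyl]chroman-3,4-diol | c1ccccc1COc1ccc2c(c1)O[C@H](c1cc(OCc3ccccc3)c(OCc3ccccc3)c(OCc3ccccc3)c1)[C@@H](OCc1ccccc1)[C@@H]2c1c([C@H]2Oc3c(Br)c(OCc4ccccc4)ccc3[C@H](O)[C@@H]2O)cc(OCc2ccccc2)c(OCc2ccccc2)c1OCc1ccccc1
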